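**Plan**

- Retrosynthesis (chroman numbering O1, C2–C8a; norbornane atoms C1n–C7n, C2n = C2): the C6/C8 formyl groups and the two O-methyl groups come off first. The dihydropyran ring is then cut at C3–C2 and at O1–C8a in one stroke, giving camphenilone 3 and alkyl iodide 17. Iodide 17 goes back to an arylacetyl imide.
- Enabling feature: spiro C2 carries O1 and lies between bridgehead C1n–H and quaternary C3n(CH3)2, so it maps onto the carbonyl carbon of a non-enolisable ketone. O1 sits on arene carbon C8a, which is meta to the oxygens on C5 and C7 and 1,4 to C3 through C4a and C4, so the alkoxide born at C2 can displace fluoride at C8a.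
- Forward: the norbornane (from (−)-camphene) and the benzene ring (from 1-fluoro-3,5-dimethoxybenzene) are bought. The dihydropyran ring is the only ring made (step 10). Diformylation and O-demethylation finish the route.
- Stereochemistry: C1n and C4n come from (−)-camphene. C4 comes from an Evans alkylation under (R)-4-benzyloxazolidinone. C2 comes from exo attack of the C3 carbanion on the norbornanone carbonyl, which leaves O1 endo as in the target.

Key step: step 10

Assumption: commercial (−)-camphene is used as the (1S,4R) enantiomer; any shortfall in its optical purity should appear after step 10 as a diastereomer of 20 that can be removed, because 17 is a single enantiomer.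

**Route**

Step 1
Reactants: 1 (−)-camphene
Product: 3 (1R,4S)-3,3-dimethylbicyclo[2.2.1]heptan-2-one (camphenilone), via ozonide 2 (not isolated)
Conditions: O3, CH2Cl2, −78 °C; then Me2S, −78 °C → rt
Reagents that add atoms: ozone, [O-][O+]=O
Why: Ozonolysis of the exocyclic 1,1-disubstituted alkene and reduction of ozonide 2 with Me2S should give the ketone without touching the two bridgehead stereocentres, which are carried over from 1.

Step 2
Reactants: 4 1-fluoro-3,5-dimethoxybenzene
Product: 5 2-bromo-1-fluoro-3,5-dimethoxybenzene
Conditions: NBS (1.0 equiv), MeCN, 0 °C → rt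
Reagents that add atoms: N-bromosuccinimide, O=C1CCC(=O)N1Br
Why: Electrophilic aromatic bromination should occur para to one methoxy group and ortho to the other, at the position flanked by the small fluorine and not at the position between the two methoxy groups, with one equivalent of NBS limiting the reaction to monobromination.

Step 3
Reactants: 5 2-bromo-1-fluoro-3,5-dimethoxybenzene; 6 (2-tert-butoxy-2-oxoethyl)zinc bromide (BrZnCH2CO2t-Bu)
Product: 7 tert-butyl (2-fluoro-4,6-dimethoxyphenyl)acetate
Conditions: Pd2(dba)3 (2 mol %), XPhos (8 mol %), THF, 65 °C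
Reagents that add atoms: none
Why: Negishi-type cross-coupling of the Reformatsky reagent (α-arylation of a zinc ester enolate on zerovalent palladium) should take place at the C–Br bond only, the bulky biaryl phosphine coping with the two ortho substituents and the C–F bond staying inert.

Step 4
Reactants: 7 tert-butyl (2-fluoro-4,6-dimethoxyphenyl)acetate
Product: 8 (2-fluoro-4,6-dimethoxyphenyl)acetic acid
Conditions: CF3CO2H, CH2Cl2, rt
Reagents that add atoms: none
Why: Acidolysis of the tert-butyl ester (E1 loss of 2-methylpropene) should free the acid, and ring tert-butylation is not expected because both free arene positions are flanked by two substituents.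

Step 5
Reactants: 8 (2-fluoro-4,6-dimethoxyphenyl)acetic acid; 9 (R)-4-benzyloxazolidin-2-one
Product: 11 (4R)-4-benzyl-3-[(2-fluoro-4,6-dimethoxyphenyl)acetyl]oxazolidin-2-one, via mixed pivalic anhydride 10 (not isolated)
Conditions: t-BuCOCl, Et3N, THF, −20 °C; then 9, LiCl, −20 °C → rt
Reagents that add atoms: none
Why: N-acylation of the oxazolidinone through the mixed pivalic anhydride under LiCl/Et3N activation is the standard way to load arylacetic acids on this auxiliary without ketene formation; no stereocentre is formed.

Step 6
Reactants: 11 (4R)-4-benzyl-3-[(2-fluoro-4,6-dimethoxyphenyl)acetyl]oxazolidin-2-one; 12 3-bromo-2-methylprop-1-ene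
Product: 14 (4R)-4-benzyl-3-[(2R)-2-(2-fluoro-4,6-dimethoxyphenyl)-4-methylpent-4-enoyl]oxazolidin-2-one, via sodium enolate 13 (not isolated)
Conditions: NaN(SiMe3)2, THF, −78 °C; then 12, −78 → −40 °C
Reagents that add atoms: none
Why: Evans asymmetric alkylation, in which the chelated Z-enolate 13 should be attacked by the allylic bromide on the face opposite the benzyl group of the (R)-auxiliary, setting the benzylic stereocentre (the future C4) as 2R.

Step 7
Reactants: 14 (4R)-4-benzyl-3-[(2R)-2-(2-fluoro-4,6-dimethoxyphenyl)-4-methylpent-4-enoyl]oxazolidin-2-one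
Product: 15 (2R)-2-(2-fluoro-4,6-dimethoxyphenyl)-4-methylpent-4-en-1-ol
Conditions: LiBH4, MeOH (1 equiv), Et2O, 0 °C
Reagents that add atoms: none
Why: Reductive cleavage of the exocyclic imide carbonyl with LiBH4 should give the primary alcohol and return the auxiliary, and the α-aryl stereocentre is not enolised under these hydride conditions.

Step 8
Reactants: 15 (2R)-2-(2-fluoro-4,6-dimethoxyphenyl)-4-methylpent-4-en-1-ol
Product: 16 (2R)-2-(2-fluoro-4,6-dimethoxyphenyl)-4-methylpentan-1-ol
Conditions: H2 (1 atm), PtO2, EtOAc, rt
Reagents that add atoms: none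
Why: Heterogeneous hydrogenation of the 1,1-disubstituted alkene turns the methallyl group into isobutyl; platinum is chosen over palladium to limit double-bond migration toward the benzylic stereocentre, and the aryl fluoride is inert.

Step 9
Reactants: 16 (2R)-2-(2-fluoro-4,6-dimethoxyphenyl)-4-methylpentan-1-ol
Product: 17 1-fluoro-2-[(2R)-1-iodo-4-methylpentan-2-yl]-3,5-dimethoxybenzene
Conditions: I2, PPh3, imidazole, CH2Cl2, 0 °C → rt
Reagents that add atoms: iodine, II
Why: Appel-type iodination (SN2 displacement of the oxyphosphonium group by iodide at the primary carbon) leaves the adjacent stereocentre untouched and provides the substrate for iodine–lithium exchange.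

Step 10
Reactants: 17 1-fluoro-2-[(2R)-1-iodo-4-methylpentan-2-yl]-3,5-dimethoxybenzene; 3 (1R,4S)-camphenilone
Product: 20 (1R,2R,4S,4'S)-5',7'-dimethoxy-3,3-dimethyl-4'-(2-methylpropyl)-3',4'-dihydrospiro[bicyclo[2.2.1]heptane-2,2'-chromene], via alkyllithium 18 (not isolated), via lithium alkoxide 19 (not isolated)
Conditions: t-BuLi (2.0 equiv per 17), Et2O/pentane, −78 °C; then 3, −78 → 0 °C; then KOt-Bu, THF/DMPU, 65 °C
Reagents that add atoms: none
Why: Iodine–lithium exchange gives primary alkyllithium 18, whose carbanionic C3 adds to the carbonyl carbon (C2) of the non-enolisable ketone 3 to form the C3–C2 bond and lithium alkoxide 19; after cation exchange to potassium in DMPU the alkoxide oxygen attacks C8a and expels fluoride by addition–elimination (SNAr), forming the O1–C8a bond. The closest known reaction types are the 1,2-addition of organolithium and Grignard reagents to camphenilone and fenchone and the intramolecular alkoxide SNAr on non-activated fluoroarenes that gives chromans. The dihydropyran ring is the only ring closed, in a six-membered exo mode, the oxygen attacking the arene carbon whose π bond to C8 lies outside the new ring. The new stereocentre C2 is set by exo attack of C3 on the norbornanone carbonyl (the endo face is screened by the C5n–C6n bridge and the endo methyl group, as in the addition of methyl Grignard reagent that gives methylcamphenilol), which places C3 exo and O1 endo; C4 is carried in unchanged from 17. The step needs 1,2-addition to win over proton transfer from the arene C–H between F and OMe and over β-hydride reduction, which the absence of α-hydrogens in 3 and the fast exchange and addition at −78 °C in ether should secure; it also needs displacement at C8a and not at the equally near methoxy-bearing C5, which is secured by fluoride being by far the better nucleofuge and by the two meta methoxy groups stabilising the anionic transition state inductively.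

Step 11
Reactants: 20 (1R,2R,4S,4'S)-5',7'-dimethoxy-3,3-dimethyl-4'-(2-methylpropyl)-3',4'-dihydrospiro[bicyclo[2.2.1]heptane-2,2'-chromene]
Product: 21 (1R,2R,4S,4'S)-5',7'-dimethoxy-3,3-dimethyl-4'-(2-methylpropyl)-3',4'-dihydrospiro[bicyclo[2.2.1]heptane-2,2'-chromene]-6',8'-dicarbaldehyde
Conditions: Cl2CHOMe (6 equiv), TiCl4 (6 equiv), CH2Cl2, −78 → 0 °C; then H2O
Reagents that add atoms: dichloromethyl methyl ether, COC(Cl)Cl; water, O
Why: Rieche formylation (electrophilic substitution by the chloro(methoxy)methyl cation) should formylate C6 and C8, the only unsubstituted ring carbons and each ortho or para to three oxygen substituents, while the low temperature guards the tertiary C2–O1 bond against ionisation.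

Step 12
Reactants: 21 (1R,2R,4S,4'S)-5',7'-dimethoxy-3,3-dimethyl-4'-(2-methylpropyl)-3',4'-dihydrospiro[bicyclo[2.2.1]heptane-2,2'-chromene]-6',8'-dicarbaldehyde
Product: 22 (1R,2R,4S,4'S)-5',7'-dihydroxy-3,3-dimethyl-4'-(2-methylpropyl)-3',4'-dihydrospiro[bicyclo[2.2.1]heptane-2,2'-chromene]-6',8'-dicarbaldehyde (CNP0150011.1)
Conditions: LiSC6H4Me-4 (from 4-methylbenzenethiol and n-BuLi), HMPA, toluene, 110 °C; then 1 M HCl
Reagents that add atoms: none
Why: Nucleophilic O-demethylation (SN2 attack of the soft thiolate on the methyl carbons of the two methoxy groups, each a vinylogous methyl ester through its ortho formyl group) should free both phenols, while the tertiary, bridged C2–O1 bond cannot undergo SN2 and no acid is present to ionise it.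

**Compound list**

1 | (−)-camphene, (1S,4R)-2,2-dimethyl-3-methylidenebicyclo[2.2.1]heptane | C=C1[C@@H]2CC[C@@H](C2)C1(C)C | starting material
2 | camphene ozonide (spiro-1,2,4-trioxolane, spiro centre not defined) | C1OOC2(O1)[C@@H]3CC[C@@H](C3)C2(C)C | intermediate
3 | (1R,4S)-3,3-dimethylbicyclo[2.2.1]heptan-2-one (camphenilone) | O=C1[C@@H]2CC[C@@H](C2)C1(C)C | intermediate
4 | 1-fluoro-3,5-dimethoxybenzene | COc1cc(F)cc(OC)c1 | starting material
5 | 2-bromo-1-fluoro-3,5-dimethoxybenzene | COc1cc(F)c(Br)c(OC)c1 | intermediate
6 | (2-tert-butoxy-2-oxoethyl)zinc bromide | CC(C)(C)OC(=O)C[Zn]Br | starting material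
7 | tert-butyl (2-fluoro-4,6-dimethoxyphenyl)acetate | COc1cc(F)c(CC(=O)OC(C)(C)C)c(OC)c1 | intermediate
8 | (2-fluoro-4,6-dimethoxyphenyl)acetic acid | COc1cc(F)c(CC(=O)O)c(OC)c1 | intermediate
9 | (R)-4-benzyloxazolidin-2-one | O=C1N[C@H](Cc2ccccc2)CO1 | starting material
10 | (2-fluoro-4,6-dimethoxyphenyl)acetic pivalic anhydride | COc1cc(F)c(CC(=O)OC(=O)C(C)(C)C)c(OC)c1 | intermediate
11 | (4R)-4-benzyl-3-[(2-fluoro-4,6-dimethoxyphenyl)acetyl]oxazolidin-2-one | COc1cc(F)c(CC(=O)N2[C@H](Cc3ccccc3)COC2=O)c(OC)c1 | intermediate
12 | 3-bromo-2-methylprop-1-ene | C=C(C)CBr | starting material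
13 | sodium Z-enolate of 11 | [Na+].[O-]/C(=C\c1c(F)cc(OC)cc1OC)N1[C@H](Cc2ccccc2)COC1=O | intermediate
14 | (4R)-4-benzyl-3-[(2R)-2-(2-fluoro-4,6-dimethoxyphenyl)-4-methylpent-4-enoyl]oxazolidin-2-one | C=C(C)C[C@H](c1c(F)cc(OC)cc1OC)C(=O)N1[C@H](Cc2ccccc2)COC1=O | intermediate
15 | (2R)-2-(2-fluoro-4,6-dimethoxyphenyl)-4-methylpent-4-en-1-ol | C=C(C)C[C@H](c1c(F)cc(OC)cc1OC)CO | intermediate
16 | (2R)-2-(2-fluoro-4,6-dimethoxyphenyl)-4-methylpentan-1-ol | CC(C)C[C@H](c1c(F)cc(OC)cc1OC)CO | intermediate
17 | 1-fluoro-2-[(2R)-1-iodo-4-methylpentan-2-yl]-3,5-dimethoxybenzene | CC(C)C[C@H](c1c(F)cc(OC)cc1OC)CI | intermediate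
18 | [(2R)-2-(2-fluoro-4,6-dimethoxyphenyl)-4-methylpentyl]lithium | CC(C)C[C@H](c1c(F)cc(OC)cc1OC)C[Li] | intermediate
19 | lithium (1R,2R,4S)-2-[(2S)-2-(2-fluoro-4,6-dimethoxyphenyl)-4-methylpentyl]-3,3-dimethylbicyclo[2.2.1]heptan-2-olate (O endo, side chain exo) | CC(C)C[C@H](c1c(F)cc(OC)cc1OC)C[C@@]2(O[Li])[C@@H]1CC[C@@H](C1)C2(C)C | intermediate
20 | (1R,2R,4S,4'S)-5',7'-dimethoxy-3,3-dimethyl-4'-(2-methylpropyl)-3',4'-dihydrospiro[bicyclo[2.2.1]heptane-2,2'-chromene] | CC(C)C[C@H]1C[C@@]2(Oc3cc(OC)cc(OC)c31)[C@@H]1CC[C@@H](C1)C2(C)C | intermediate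
21 | (1R,2R,4S,4'S)-5',7'-dimethoxy-3,3-dimethyl-4'-(2-methylpropyl)-3',4'-dihydrospiro[bicyclo[2.2.1]heptane-2,2'-chromene]-6',8'-dicarbaldehyde | CC(C)C[C@H]1C[C@@]2(Oc3c(C=O)c(OC)c(C=O)c(OC)c31)[C@@H]1CC[C@@H](C1)C2(C)C | intermediate
22 | (1R,2R,4S,4'S)-5',7'-dihydroxy-3,3-dimethyl-4'-(2-methylpropyl)-3',4'-dihydrospiro[bicyclo[2.2.1]heptane-2,2'-chromene]-6',8'-dicarbaldehyde | CC(C)C[C@H]1C[C@@]2(Oc3c(C=O)c(O)c(C=O)c(O)c31)[C@@H]1CC[C@@H](C1)C2(C)C | target

**Step count and risks**

Total step count: 12. Longest linear sequence: 11 steps (steps 2–12, from 4); step 1 is a one-step branch that joins at step 10.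

Steps most likely to fail:

1. Step 10. The alkyllithium may be consumed by proton transfer from the arene C–H between F and OMe, or may deliver a β-hydride to the hindered ketone in place of adding to it. The fluoride displacement on the electron-rich ring may also be too slow. The fallback sets out from 17 and 3 and comes back at 20. Alkyllithium 18 is made as before and transmetallated with CeCl3 in THF at −78 °C to organocerium reagent F1, which is much less basic and should add cleanly to 3 from the exo face. Aqueous work-up gives tertiary alcohol F2, which is isolated. The ring is then closed by elimination–addition instead of addition–elimination. s-BuLi (2.5 equiv) in THF at −78 °C deprotonates the hydroxyl group and the arene C–H between F and OMe. On warming, LiF is lost to give aryne F3. The tethered alkoxide adds to the aryne carbon next to the side chain (six-membered closure, the negative charge ending ortho to the methoxy group) to give aryllithium F4, which is protonated on work-up to 20.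

2. Step 11. Once the first formyl group is in place the aryloxy group becomes a better leaving group, so the Lewis acid may ionise the tertiary C2–O1 bond and trigger skeletal rearrangement; the second formylation may also stall on the deactivated ring. The fallback sets out from 20 and comes back at 21 without a Lewis acid. NBS (2.1 equiv, MeCN, 0 °C) brominates the two free positions to give 6',8'-dibromide F5. Double bromine–lithium exchange (t-BuLi, THF, −78 °C) gives dilithio arene F6, which is quenched with DMF and hydrolysed to dialdehyde 21.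

3. Step 12. The second demethylation may stall once the first phenoxide has formed, or the thiolate may add to the formyl groups or attack C8a. The fallback sets out from 20 and comes back at 22, changing the order of events. Both methyl ethers of 20 are cleaved before any aldehyde is present (NaSEt in excess, DMF, 150 °C) to give 5',7'-diol F7. The free resorcinol-type ring is then formylated twice by a Vilsmeier–Haack reaction (POCl3, DMF, then aqueous hydrolysis), the method used for phloroglucinol itself, to give 22.

**Further compounds**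

F1 | step 10 | [(2R)-2-(2-fluoro-4,6-dimethoxyphenyl)-4-methylpentyl]cerium dichloride | CC(C)C[C@H](c1c(F)cc(OC)cc1OC)C[Ce](Cl)Cl
F2 | step 10 | (1R,2R,4S)-2-[(2S)-2-(2-fluoro-4,6-dimethoxyphenyl)-4-methylpentyl]-3,3-dimethylbicyclo[2.2.1]heptan-2-ol | CC(C)C[C@H](c1c(F)cc(OC)cc1OC)C[C@@]2(O)[C@@H]1CC[C@@H](C1)C2(C)C
F3 | step 10 | aryne lithium alkoxide from F2 (fluorine and the adjacent ring hydrogen removed) | CC(C)C[C@H](C1=C(OC)C=C(OC)C#C1)C[C@@]2(O[Li])[C@@H]1CC[C@@H](C1)C2(C)C
F4 | step 10 | 8'-lithio derivative of 20 | CC(C)C[C@H]1C[C@@]2(Oc3c([Li])c(OC)cc(OC)c31)[C@@H]1CC[C@@H](C1)C2(C)C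
F5 | step 11 | 6',8'-dibromo derivative of 20 | CC(C)C[C@H]1C[C@@]2(Oc3c(Br)c(OC)c(Br)c(OC)c31)[C@@H]1CC[C@@H](C1)C2(C)C
F6 | step 11 | 6',8'-dilithio derivative of 20 | CC(C)C[C@H]1C[C@@]2(Oc3c([Li])c(OC)c([Li])c(OC)c31)[C@@H]1CC[C@@H](C1)C2(C)C
F7 | step 12 | (1R,2R,4S,4'S)-3,3-dimethyl-4'-(2-methylpropyl)-3',4'-dihydrospiro[bicyclo[2.2.1]heptane-2,2'-chromene]-5',7'-diol | CC(C)C[C@H]1C[C@@]2(Oc3cc(O)cc(O)c31)[C@@H]1CC[C@@H](C1)C2(C)C
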